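## Structural features

The target is a 4-methoxycyclohex-2-enone (C1 carbonyl, C2=C3, C4 bearing OMe, C5 methylene, C6 quaternary). C6 carries an allyl group and a chain made of C7 (CHMe) and C8 (benzylic CHOH) that ends in a 3,4-dimethoxyphenyl ring. There are four stereocentres, C4 (S), C6 (S), C7 (R) and C8 (S). C6, C7 and C8 are contiguous, C7-Me and C8-OH are syn, and C4 stands 1,3 to C6 across C5 with its methoxy group cis to the C7 chain and trans to the allyl group. The fragile points are the γ-methoxy enone (base can dienolise towards C4), the electron-rich benzylic alcohol at C8 (ionisation under acid), the γ-hydroxy ketone (C8–OH can add to C1) and the terminal alkene. The real difficulty is the all-carbon quaternary C6, which has to be set in relation both to the remote C4 and to the acyclic C7/C8 pair. The key step exploits three facts: the allyl group and the C5–C4 arm are both CH2–C units on C6 and can come from two identical CH2–CH(OMe)2 groups; the C4 methoxy group is what an ionised dimethyl acetal leaves on carbon; and C2=C3 lies between a carbinol-level C1 and C4, where a (Z)-vinylsilane can sit. A temporary stereocentre at C1 can then choose between the two arms and is erased when C1 becomes the ketone.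

## Logic of the disconnections

30 to 29: the C8 O–H bond is traced to an O–Si bond. The benzylic alcohol must stay masked while C1 is oxidised, and this is the only way the two oxygens are told apart. The forward cleavage must spare the γ-methoxy enone, so buffered fluoride is required.

29 to 28: the C1 carbonyl is traced to a C1 carbinol. That carbinol is the stereochemical handle of the ring closure and must exist before it; the gain is a stereocentre that a reagent can set. The forward step must oxidise a neopentylic allylic alcohol without touching alkenes or the silyl ether.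

28 to 27: the C1 hydroxyl is traced to an acetate. An ester is preferred to a trialkylsilyl ether at this oxygen: its oxygen is a poor nucleophile towards an oxocarbenium ion, it cannot drive a pinacol-type 1,2-shift to a cation at C2, and base removes it without touching the C8 silyl ether. The forward step needs only mild methanolysis.

27 to 26: the terminal C=C of the allyl group is cut (Wittig). This turns the allyl group into a CH2–CHO arm at the same oxidation level as the arm that became C5–C4. The forward step must methylenate an enolisable aldehyde quickly and leave the acetate alone.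

26 to 24: the aldehyde is traced to its dimethyl acetal. Both C6 arms are then seen to come from the same group. The forward step must cleave an acetal next to an allylic acetate, an allylic methyl ether and an acid-sensitive benzylic silyl ether.

24 to 22: the C3–C4 bond is cut; C4–OMe goes back to an acetal and C2=C3 to a (Z)-vinylsilane. One ring and the stereocentres C4 and C6 disappear for one bond, and C6 becomes a carbon with two identical arms. The forward step must select one arm and one face of the oxocarbenium ion and must attack through the silicon-bearing carbon.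

22 to 21: the cis C2=C3 is traced to an alkyne. The vinylsilane geometry then rests on a syn semi-reduction, which must stop at the alkene.

21 to 20: the acetate is traced to the free propargylic alcohol; the forward step is a plain acylation of a hindered alcohol under conditions harmless to acetals.

20 to 19: the C1–H bond is cut back to a ynone. The controlling stereocentre then comes from a chiral catalyst and not from the substrate. The forward reduction must distinguish a quaternary flank from an alkynyl flank.

19 to 17: the C8 O–Si bond is cut and the open hydroxy ynone is recognised as the ring-chain tautomer of a lactol. The forward step must trap the open form only, and without silyl triflates, which would attack the acetals.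

17 to 14 and 15: the C1–C2 bond is cut to an alkynyl anion and a lactone carbonyl. C1 becomes a lactone carbon and the lactone holds C8–O in place. The forward addition must stop after one acetylide.

14 to 12: the two CH(OMe)2 carbons are traced to two vinyl groups. Two identical acetal arms come from two identical allyl groups. The forward cleavage must prefer the alkenes to the dimethoxyarene and must end in the open bis-acetal.

12 to 9 and 10: both C6–CH2 bonds are cut. The quaternary carbon becomes the α-methylene of a γ-lactone, and because both new groups are the same no stereochemical question arises at C6 here. The forward step needs two enolate alkylations and therefore two equivalents of 10.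

9 to 7: the lactone C1–O bond and oxidation level are traced to a 1,4-diol; the forward oxidation must choose the primary alcohol.

7 to 5: the primary C–O bond is traced to a terminal alkene (hydroboration); the forward step needs anti-Markovnikov selectivity only.

5 to 1 and 2: the C7–C8 bond is cut. Both stereocentres of the chain arise in one crotyl transfer from two simple starting materials. The forward step must be syn-selective and enantioselective.

## Other disconnections considered

Alternative 1: The cut is C6–C7 together with C8–O. In the forward step acid ionises the quinone monoketal A1 to a 2-allyl-4-methoxy-substituted dienone cation; the β-carbon of (E)-propenylveratrole A2 attacks the allyl-bearing carbon and water captures the benzylic cation, which would give the hydroxy dienone A3.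
- In its favour: it joins two simple partners and makes the quaternary C6, C7 and C8 in one operation. On convergence and step economy it is clearly better than the chosen plan, and in forming C6 it is at least its equal.
- Against it here: the cation is ambident (attack at the unsubstituted position, or closure of the benzylic cation onto the dienone in place of water capture). The C6/C7 relation depends on an open transition state, C8 would be set by unselective hydration, and nothing controls the absolute configuration. A3 still lacks C4: the C4=C5 enol ether would have to be saturated regio- and face-selectively next to the C2=C3 enone, the allyl group and a benzylic alcohol.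
- Comparison: the chosen plan is much longer, but every stereocentre has a named control element (crotylborane for C7/C8, the C1 carbinol and a chair for C6/C4). Mechanistically both are cation–alkene reactions; the chosen one is intramolecular and ends by loss of silicon, which removes the regiochemical ambiguity.

Alternative 2: The cut is C1–C6 and C4–C5 (retro-Diels–Alder) with C8–O used as a tether. In the forward step the 2-alkoxyfuran A4 adds across its tethered 1,1-disubstituted alkene to give the oxanorbornene ketal A5.
- In its favour: two ring bonds form at once, where the chosen plan makes one. C1 appears at ketone level without a temporary stereocentre, C8–O needs no protecting group, and the bridging oxygen arrives at C4 cis to the C7 chain. On these four points it is better.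
- Against it here: A4 is a hindered secondary benzylic 2-furyl ether, hard to make and labile to acid. The dienophile is unactivated and furan cycloadditions are reversible, so the equilibrium may not favour A5. After opening of the ketal, C4–OH would have to be methylated in the presence of the freed C8–OH and a base-sensitive γ-hydroxy enone.
- Comparison: the pericyclic step is stereospecific where the chosen step relies on conformational preference. Step count could be equal or lower if A4 were accessible; the risk moves to precursor synthesis and to the late differentiation of two hydroxyl groups.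

Alternative 3: The cut is the C4–O bond made in an iodolactonisation. In the forward step the diallyl acid A6 with I2 and NaHCO3 would give the iodomethyl δ-lactone A7, fixing C6 and C4 relative to C7.
- In its favour: selection between two diastereotopic allyl groups through a chair with equatorial substituents is the same problem as in the chosen plan, but in a reaction class with a long record of such selections. On precedent for the group selection it is better, and it leaves useful handles (iodide, lactone, ketal).
- Against it here: the carbocycle is not yet formed. C2–C3 must be closed later by enolate alkylation and C2=C3 introduced by dehydrogenation. The C4 oxygen is tied up as the lactone oxygen and must be freed and methylated. C8 is at the carboxyl level, so the aryl group and the C8 configuration must be added late by ketone formation and diastereoselective reduction. The absolute configuration rests on one α-methyl centre next to a quaternary carbon.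
- Comparison: both plans desymmetrise a C6 with two equal arms. The chosen plan forms the ring, the alkene and the C4 ether in the same step and has C7/C8 in place from the start, so it is shorter; the alternative is safer in the selection step alone.

Key step: step 11

Assumption: the (Z)-crotylborane carrying isopinocampheyl groups from (+)-α-pinene is taken to attack the Si face of an aryl aldehyde, as the parent allylborane does; locants C1 to C8 of the target are used for all intermediates.

## Route

Step 1
Reactants: 1 veratraldehyde; 2 cis-but-2-ene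
Product: 5 (1S,2R)-1-(3,4-dimethoxyphenyl)-2-methylbut-3-en-1-ol, via (Z)-crotylpotassium 3 (not isolated), via (Z)-crotyldiisopinocampheylborane 4 (not isolated)
Conditions: 2, KOt-Bu, n-BuLi, THF, −78 to −45 °C; (−)-Ipc2BOMe, −78 °C; BF3·OEt2; 1, −78 °C; NaOH, H2O2, rt
Reagents that add atoms: none
Why: Brown asymmetric crotylboration through a closed chair transition state, so the Z geometry of the crotyl unit becomes the syn relation of C7-Me and C8-OH. The isopinocampheyl groups direct attack to the Si face of the aldehyde, which sets C8 (S) and C7 (R).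

Step 2
Reactants: 5 (1S,2R)-1-(3,4-dimethoxyphenyl)-2-methylbut-3-en-1-ol
Product: 7 (1S,2R)-1-(3,4-dimethoxyphenyl)-2-methylbutane-1,4-diol, via O,C-bis(9-BBN) adduct 6 (not isolated)
Conditions: 9-BBN (2.5 equiv), THF, 0 °C to rt; NaOH, H2O2, 0 °C to rt
Reagents that add atoms: hydrogen peroxide, OO
Why: Anti-Markovnikov hydroboration–oxidation of the terminal alkene. The free hydroxyl only consumes one B–H, and no stereocentre is touched.

Step 3
Reactants: 7 (1S,2R)-1-(3,4-dimethoxyphenyl)-2-methylbutane-1,4-diol
Product: 9 (4R,5S)-5-(3,4-dimethoxyphenyl)-4-methyloxolan-2-one, via lactol 8 (not isolated)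
Conditions: TEMPO (0.1 equiv), PhI(OAc)2 (2.5 equiv), CH2Cl2, rt
Reagents that add atoms: none
Why: Oxoammonium (TEMPO) oxidation selects the primary alcohol. The hydroxy aldehyde closes to the lactol, which is oxidised again to the γ-lactone before the hindered benzylic alcohol reacts; C7-Me and C8-aryl end up cis on the ring.

Step 4
Reactants: 9 (4R,5S)-5-(3,4-dimethoxyphenyl)-4-methyloxolan-2-one; 10 allyl bromide (two equivalents in all)
Product: 12 (4R,5S)-3,3-diallyl-5-(3,4-dimethoxyphenyl)-4-methyloxolan-2-one, via monoallyl lactone 11 (not isolated)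
Conditions: LiN(i-Pr)2 (1.1 equiv), THF, −78 °C, then 10 (1.05 equiv), to −20 °C; recool to −78 °C, LiN(i-Pr)2 (1.3 equiv), DMPU, then 10 (1.5 equiv), to 0 °C
Reagents that add atoms: allyl bromide (second equivalent of 10), C=CCBr
Why: Two successive lactone enolate alkylations, each consuming one equivalent of 10; the first charge of 10 is kept near stoichiometric so that the second charge of base meets the monoallyl lactone and not free halide. The first allyl group enters anti to the C7 methyl; the second makes C6 quaternary with two identical groups, so no configuration has to be controlled. The enolate has no β-leaving group.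

Step 5
Reactants: 12 (4R,5S)-3,3-diallyl-5-(3,4-dimethoxyphenyl)-4-methyloxolan-2-one
Product: 14 (4R,5S)-3,3-bis(2,2-dimethoxyethyl)-5-(3,4-dimethoxyphenyl)-4-methyloxolan-2-one, via dialdehyde 13 (not isolated)
Conditions: O3, CH2Cl2/MeOH, Sudan red 7B, −78 °C; Me2S, to rt; HC(OMe)3, CSA (cat.), MeOH, rt
Reagents that add atoms: trimethyl orthoformate, COC(OC)OC; methanol, CO
Why: Ozonolysis with reductive work-up; terminal alkenes react much faster than the dimethoxyarene and the dye marks the end point. Acid-catalysed acetalisation follows, and the orthoformate removes water and so favours the open bis(dimethyl acetal) over a cyclic acetal.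

Step 6
Reactants: 14 (4R,5S)-3,3-bis(2,2-dimethoxyethyl)-5-(3,4-dimethoxyphenyl)-4-methyloxolan-2-one; 15 trimethylsilylacetylene
Product: 17 (4R,5S)-3,3-bis(2,2-dimethoxyethyl)-5-(3,4-dimethoxyphenyl)-4-methyl-2-[(trimethylsilyl)ethynyl]oxolan-2-ol (anomer mixture), via lithium (trimethylsilyl)acetylide 16 (not isolated)
Conditions: 15, n-BuLi, THF, −78 °C; 14, −78 to −40 °C; sat. aq. NH4Cl
Reagents that add atoms: none
Why: 1,2-Addition of an alkynyllithium to a lactone stops at the tetrahedral lithium hemiketal at low temperature. The carbonyl has no α-hydrogen, so enolisation cannot compete, and acetals are inert to the reagent.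

Step 7
Reactants: 17 (4R,5S)-3,3-bis(2,2-dimethoxyethyl)-5-(3,4-dimethoxyphenyl)-4-methyl-2-[(trimethylsilyl)ethynyl]oxolan-2-ol
Product: 19 (5R,6S)-6-[(tert-butyldimethylsilyl)oxy]-6-(3,4-dimethoxyphenyl)-4,4-bis(2,2-dimethoxyethyl)-5-methyl-1-(trimethylsilyl)hex-1-yn-3-one, via open-chain hydroxy ynone 18 (not isolated)
Conditions: TBSCl, imidazole, DMF, rt to 40 °C
Reagents that add atoms: tert-butyldimethylsilyl chloride, CC(C)(C)[Si](C)(C)Cl
Why: Silylation under ring-chain tautomerism: the tertiary neopentylic lactol hydroxyl is too hindered, so the secondary C8 hydroxyl of the open form is trapped and the equilibrium is drained. Chlorosilane with imidazole is used because silyl triflates would attack the dimethyl acetals.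

Step 8
Reactants: 19 (5R,6S)-6-[(tert-butyldimethylsilyl)oxy]-6-(3,4-dimethoxyphenyl)-4,4-bis(2,2-dimethoxyethyl)-5-methyl-1-(trimethylsilyl)hex-1-yn-3-one
Product: 20 (3S,5R,6S)-6-[(tert-butyldimethylsilyl)oxy]-6-(3,4-dimethoxyphenyl)-4,4-bis(2,2-dimethoxyethyl)-5-methyl-1-(trimethylsilyl)hex-1-yn-3-ol
Conditions: (S)-2-methyl-CBS-oxazaborolidine (0.5 equiv), BH3·SMe2 (1.5 equiv), THF, −30 °C; MeOH
Reagents that add atoms: none
Why: Corey–Bakshi–Shibata reduction: the ketone binds the catalyst with the quaternary C6 as the large flank and the alkynyl group as the small one, and the (S)-catalyst delivers hydride to the face that gives the required C1 carbinol. It is named (S) here because the silylalkyne outranks C6, and (R) once the alkyne is reduced.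

Step 9
Reactants: 20 (3S,5R,6S)-6-[(tert-butyldimethylsilyl)oxy]-6-(3,4-dimethoxyphenyl)-4,4-bis(2,2-dimethoxyethyl)-5-methyl-1-(trimethylsilyl)hex-1-yn-3-ol
Product: 21 (3S,5R,6S)-6-[(tert-butyldimethylsilyl)oxy]-6-(3,4-dimethoxyphenyl)-4,4-bis(2,2-dimethoxyethyl)-5-methyl-1-(trimethylsilyl)hex-1-yn-3-yl acetate
Conditions: Ac2O, pyridine, DMAP (cat.), CH2Cl2, rt
Reagents that add atoms: acetic anhydride, CC(=O)OC(C)=O
Why: DMAP-catalysed acylation of a hindered secondary alcohol under conditions that leave acetals alone. The acetate is chosen over a silyl ether for the reasons given for the 28 to 27 disconnection.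

Step 10
Reactants: 21 (3S,5R,6S)-6-[(tert-butyldimethylsilyl)oxy]-6-(3,4-dimethoxyphenyl)-4,4-bis(2,2-dimethoxyethyl)-5-methyl-1-(trimethylsilyl)hex-1-yn-3-yl acetate
Product: 22 (1Z,3R,5R,6S)-6-[(tert-butyldimethylsilyl)oxy]-6-(3,4-dimethoxyphenyl)-4,4-bis(2,2-dimethoxyethyl)-5-methyl-1-(trimethylsilyl)hex-1-en-3-yl acetate
Conditions: H2 (1 atm), Pd/CaCO3 poisoned with Pb(OAc)2, quinoline, EtOAc, rt
Reagents that add atoms: none
Why: Lindlar semi-hydrogenation adds H2 syn to the silylalkyne and gives the (Z)-vinylsilane. The poisoned catalyst leaves the benzylic C–O bond, the propargylic acetate and the arene intact.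

Step 11
Reactants: 22 (1Z,3R,5R,6S)-6-[(tert-butyldimethylsilyl)oxy]-6-(3,4-dimethoxyphenyl)-4,4-bis(2,2-dimethoxyethyl)-5-methyl-1-(trimethylsilyl)hex-1-en-3-yl acetate
Product: 24 (1R,4S,6R)-6-[(1S,2R)-1-[(tert-butyldimethylsilyl)oxy]-1-(3,4-dimethoxyphenyl)propan-2-yl]-6-(2,2-dimethoxyethyl)-4-methoxycyclohex-2-en-1-yl acetate, via methyl oxocarbenium triflate 23 (not isolated)
Conditions: Me3SiOTf (0.5 equiv), 2,6-di-tert-butyl-4-methylpyridine (0.6 equiv), CH2Cl2, −78 °C; pyridine, then aq. NaHCO3
Reagents that add atoms: none
Why: Me3SiOTf reversibly ionises either dimethyl acetal to an (E)-methyl oxocarbenium ion; the (Z)-vinylsilane attacks it through the silicon-bearing carbon C3, the charge developing at C2 is taken up by the C3–Si bond, and silicon leaves to triflate, so the promoter is regenerated and C2=C3 stays cis inside the ring. The closest known reaction type is the acetal-initiated, vinylsilane-terminated cationic cyclisation to cyclohexenes. The six-membered ring closes with both alkene carbons inside it (6-endo with respect to the vinylsilane, exo with respect to the C=O+ bond) through a chair. C6 is set by arm selection: allylic 1,3-strain with the cis SiMe3 group forces C1–H into the alkene plane and the acetoxy group pseudoequatorial, and only the arm that keeps the branched C7 chain equatorial and leaves the other, unbranched arm axial fits this chair. C4 is set by the oxocarbenium face: the methoxy group stays equatorial, away from the axial arm on C6, so it ends cis to the C7 chain and trans to the acetate. The step needs selection between two diastereotopic arms, between two oxocarbenium faces and between C3 and C2 of the alkene; the C1 stereocentre and the size difference of the C6 substituents secure the first two, and silicon secures the third. The acetate at C1 (no oxygen nucleophile, no pinacol-type shift) and the buffered low-temperature conditions are meant to keep the benzylic silyl ether, the second acetal and the vinylsilane from reacting by other paths.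

Step 12
Reactants: 24 (1R,4S,6R)-6-[(1S,2R)-1-[(tert-butyldimethylsilyl)oxy]-1-(3,4-dimethoxyphenyl)propan-2-yl]-6-(2,2-dimethoxyethyl)-4-methoxycyclohex-2-en-1-yl acetate
Product: 26 (1R,4S,6R)-6-[(1S,2R)-1-[(tert-butyldimethylsilyl)oxy]-1-(3,4-dimethoxyphenyl)propan-2-yl]-4-methoxy-6-(2-oxoethyl)cyclohex-2-en-1-yl acetate, via collidinium adduct 25 (not isolated)
Conditions: Et3SiOTf (2 equiv), 2,4,6-collidine (3 equiv), CH2Cl2, 0 °C; H2O, rt
Reagents that add atoms: water, O
Why: Silyl triflate and pyridine-base cleavage of a dimethyl acetal: the acetal is converted into an α-methoxyalkyl pyridinium salt, which water hydrolyses to the aldehyde. The medium is never acidic, so the benzylic silyl ether, the allylic acetate and the allylic methyl ether should survive.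

Step 13
Reactants: 26 (1R,4S,6R)-6-[(1S,2R)-1-[(tert-butyldimethylsilyl)oxy]-1-(3,4-dimethoxyphenyl)propan-2-yl]-4-methoxy-6-(2-oxoethyl)cyclohex-2-en-1-yl acetate
Product: 27 (1R,4S,6S)-6-allyl-6-[(1S,2R)-1-[(tert-butyldimethylsilyl)oxy]-1-(3,4-dimethoxyphenyl)propan-2-yl]-4-methoxycyclohex-2-en-1-yl acetate
Conditions: Ph3PCH3Br, KN(SiMe3)2, THF, 0 °C; 26, −78 to 0 °C
Reagents that add atoms: methyltriphenylphosphonium bromide, C[P+](c1ccccc1)(c1ccccc1)c1ccccc1.[Br-]
Why: Wittig methylenation of the aldehyde is fast at low temperature, where the ylide does not attack the hindered secondary acetate. The CH2–CHO arm becomes the allyl group.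

Step 14
Reactants: 27 (1R,4S,6S)-6-allyl-6-[(1S,2R)-1-[(tert-butyldimethylsilyl)oxy]-1-(3,4-dimethoxyphenyl)propan-2-yl]-4-methoxycyclohex-2-en-1-yl acetate
Product: 28 (1R,4S,6S)-6-allyl-6-[(1S,2R)-1-[(tert-butyldimethylsilyl)oxy]-1-(3,4-dimethoxyphenyl)propan-2-yl]-4-methoxycyclohex-2-en-1-ol
Conditions: K2CO3 (cat.), MeOH, rt
Reagents that add atoms: none
Why: Base-catalysed transesterification removes the only ester; the silyl ether, the methyl ether and both alkenes are inert to methanolic carbonate.

Step 15
Reactants: 28 (1R,4S,6S)-6-allyl-6-[(1S,2R)-1-[(tert-butyldimethylsilyl)oxy]-1-(3,4-dimethoxyphenyl)propan-2-yl]-4-methoxycyclohex-2-en-1-ol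
Product: 29 (4S,6S)-6-allyl-6-[(1S,2R)-1-[(tert-butyldimethylsilyl)oxy]-1-(3,4-dimethoxyphenyl)propan-2-yl]-4-methoxycyclohex-2-en-1-one
Conditions: Dess–Martin periodinane, NaHCO3, CH2Cl2, 0 °C to rt
Reagents that add atoms: none
Why: Dess–Martin oxidation of the hindered allylic alcohol under buffered conditions gives the enone and erases the controlling C1 stereocentre. C6 is quaternary, so nothing can epimerise next to the new carbonyl.

Step 16
Reactants: 29 (4S,6S)-6-allyl-6-[(1S,2R)-1-[(tert-butyldimethylsilyl)oxy]-1-(3,4-dimethoxyphenyl)propan-2-yl]-4-methoxycyclohex-2-en-1-one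
Product: 30 (4S,6S)-6-allyl-6-[(1S,2R)-1-(3,4-dimethoxyphenyl)-1-hydroxypropan-2-yl]-4-methoxycyclohex-2-en-1-one
Conditions: HF·pyridine, pyridine, THF, 0 °C to rt
Reagents that add atoms: none
Why: Fluoride-mediated desilylation in a pyridine-buffered medium frees the C8 alcohol. The conditions are neither basic enough to dienolise the enone towards C4 nor acidic enough to ionise the benzylic position.

## Compound list

1 | veratraldehyde (3,4-dimethoxybenzaldehyde) | COc1ccc(C=O)cc1OC | starting material
2 | cis-but-2-ene | C/C=C\C | starting material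
3 | (Z)-but-2-enylpotassium | C/C=C\[CH2-].[K+] | intermediate
4 | (Z)-but-2-enyl-diisopinocampheylborane, isopinocampheyl groups from (+)-α-pinene | C[C@H]1[C@@H](C[C@@H]2C[C@H]1C2(C)C)B(C/C=C\C)[C@@H]1C[C@@H]2C[C@H]([C@H]1C)C2(C)C | intermediate
5 | (1S,2R)-1-(3,4-dimethoxyphenyl)-2-methylbut-3-en-1-ol | C=C[C@@H](C)[C@H](O)c1ccc(OC)c(OC)c1 | intermediate
6 | O,C-bis(9-borabicyclo[3.3.1]nonan-9-yl) adduct of 5 (C–B at the terminal carbon, O–B at C8) | C1CCC2CCCC1B2CC[C@@H](C)[C@H](OB1C2CCCC1CCC2)c1ccc(OC)c(OC)c1 | intermediate
7 | (1S,2R)-1-(3,4-dimethoxyphenyl)-2-methylbutane-1,4-diol | OCC[C@@H](C)[C@H](O)c1ccc(OC)c(OC)c1 | intermediate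
8 | (4R,5S)-5-(3,4-dimethoxyphenyl)-4-methyloxolan-2-ol (anomer mixture) | OC1C[C@@H](C)[C@@H](c2ccc(OC)c(OC)c2)O1 | intermediate
9 | (4R,5S)-5-(3,4-dimethoxyphenyl)-4-methyloxolan-2-one | O=C1C[C@@H](C)[C@@H](c2ccc(OC)c(OC)c2)O1 | intermediate
10 | allyl bromide | C=CCBr | starting material
11 | (3R,4R,5S)-3-allyl-5-(3,4-dimethoxyphenyl)-4-methyloxolan-2-one | O=C1[C@H](CC=C)[C@@H](C)[C@@H](c2ccc(OC)c(OC)c2)O1 | intermediate
12 | (4R,5S)-3,3-diallyl-5-(3,4-dimethoxyphenyl)-4-methyloxolan-2-one | O=C1C(CC=C)(CC=C)[C@@H](C)[C@@H](c2ccc(OC)c(OC)c2)O1 | intermediate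
13 | 2,2'-[(4R,5S)-5-(3,4-dimethoxyphenyl)-4-methyl-2-oxooxolane-3,3-diyl]diacetaldehyde | O=CCC1(CC=O)[C@@H](C)[C@@H](c2ccc(OC)c(OC)c2)OC1=O | intermediate
14 | (4R,5S)-3,3-bis(2,2-dimethoxyethyl)-5-(3,4-dimethoxyphenyl)-4-methyloxolan-2-one | COC(OC)CC1(CC(OC)OC)[C@@H](C)[C@@H](c2ccc(OC)c(OC)c2)OC1=O | intermediate
15 | trimethylsilylacetylene | C#C[Si](C)(C)C | starting material
16 | lithium (trimethylsilyl)acetylide | [Li+].[C-]#C[Si](C)(C)C | intermediate
17 | (4R,5S)-3,3-bis(2,2-dimethoxyethyl)-5-(3,4-dimethoxyphenyl)-4-methyl-2-[(trimethylsilyl)ethynyl]oxolan-2-ol (anomer mixture) | COC(OC)CC1(CC(OC)OC)[C@@H](C)[C@@H](c2ccc(OC)c(OC)c2)OC1(O)C#C[Si](C)(C)C | intermediate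
18 | (5R,6S)-6-(3,4-dimethoxyphenyl)-4,4-bis(2,2-dimethoxyethyl)-6-hydroxy-5-methyl-1-(trimethylsilyl)hex-1-yn-3-one | COC(OC)CC(CC(OC)OC)([C@@H](C)[C@H](O)c1ccc(OC)c(OC)c1)C(=O)C#C[Si](C)(C)C | intermediate
19 | (5R,6S)-6-[(tert-butyldimethylsilyl)oxy]-6-(3,4-dimethoxyphenyl)-4,4-bis(2,2-dimethoxyethyl)-5-methyl-1-(trimethylsilyl)hex-1-yn-3-one | COC(OC)CC(CC(OC)OC)([C@@H](C)[C@H](O[Si](C)(C)C(C)(C)C)c1ccc(OC)c(OC)c1)C(=O)C#C[Si](C)(C)C | intermediate
20 | (3S,5R,6S)-6-[(tert-butyldimethylsilyl)oxy]-6-(3,4-dimethoxyphenyl)-4,4-bis(2,2-dimethoxyethyl)-5-methyl-1-(trimethylsilyl)hex-1-yn-3-ol | COC(OC)CC(CC(OC)OC)([C@@H](C)[C@H](O[Si](C)(C)C(C)(C)C)c1ccc(OC)c(OC)c1)[C@H](O)C#C[Si](C)(C)C | intermediate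
21 | (3S,5R,6S)-6-[(tert-butyldimethylsilyl)oxy]-6-(3,4-dimethoxyphenyl)-4,4-bis(2,2-dimethoxyethyl)-5-methyl-1-(trimethylsilyl)hex-1-yn-3-yl acetate | COC(OC)CC(CC(OC)OC)([C@@H](C)[C@H](O[Si](C)(C)C(C)(C)C)c1ccc(OC)c(OC)c1)[C@H](OC(C)=O)C#C[Si](C)(C)C | intermediate
22 | (1Z,3R,5R,6S)-6-[(tert-butyldimethylsilyl)oxy]-6-(3,4-dimethoxyphenyl)-4,4-bis(2,2-dimethoxyethyl)-5-methyl-1-(trimethylsilyl)hex-1-en-3-yl acetate (precursor of the key step) | COC(OC)CC(CC(OC)OC)([C@@H](C)[C@H](O[Si](C)(C)C(C)(C)C)c1ccc(OC)c(OC)c1)[C@H](OC(C)=O)/C=C\[Si](C)(C)C | intermediate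
23 | methyl oxocarbenium triflate formed from the cyclising acetal arm of 22 | C[O+]=CC[C@@](CC(OC)OC)([C@@H](C)[C@H](O[Si](C)(C)C(C)(C)C)c1ccc(OC)c(OC)c1)[C@H](OC(C)=O)/C=C\[Si](C)(C)C.[O-]S(=O)(=O)C(F)(F)F | intermediate
24 | (1R,4S,6R)-6-[(1S,2R)-1-[(tert-butyldimethylsilyl)oxy]-1-(3,4-dimethoxyphenyl)propan-2-yl]-6-(2,2-dimethoxyethyl)-4-methoxycyclohex-2-en-1-yl acetate (product of the key step) | COC(OC)C[C@@]1([C@@H](C)[C@H](O[Si](C)(C)C(C)(C)C)c2ccc(OC)c(OC)c2)C[C@H](OC)C=C[C@H]1OC(C)=O | intermediate
25 | 1-(1-methoxyalkyl)-2,4,6-trimethylpyridinium triflate derived from the acetal arm of 24 (epimer mixture at the new carbon) | COC(C[C@@]1([C@@H](C)[C@H](O[Si](C)(C)C(C)(C)C)c2ccc(OC)c(OC)c2)C[C@H](OC)C=C[C@H]1OC(C)=O)[n+]1c(C)cc(C)cc1C.[O-]S(=O)(=O)C(F)(F)F | intermediate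
26 | (1R,4S,6R)-6-[(1S,2R)-1-[(tert-butyldimethylsilyl)oxy]-1-(3,4-dimethoxyphenyl)propan-2-yl]-4-methoxy-6-(2-oxoethyl)cyclohex-2-en-1-yl acetate | O=CC[C@@]1([C@@H](C)[C@H](O[Si](C)(C)C(C)(C)C)c2ccc(OC)c(OC)c2)C[C@H](OC)C=C[C@H]1OC(C)=O | intermediate
27 | (1R,4S,6S)-6-allyl-6-[(1S,2R)-1-[(tert-butyldimethylsilyl)oxy]-1-(3,4-dimethoxyphenyl)propan-2-yl]-4-methoxycyclohex-2-en-1-yl acetate | C=CC[C@@]1([C@@H](C)[C@H](O[Si](C)(C)C(C)(C)C)c2ccc(OC)c(OC)c2)C[C@H](OC)C=C[C@H]1OC(C)=O | intermediate
28 | (1R,4S,6S)-6-allyl-6-[(1S,2R)-1-[(tert-butyldimethylsilyl)oxy]-1-(3,4-dimethoxyphenyl)propan-2-yl]-4-methoxycyclohex-2-en-1-ol | C=CC[C@@]1([C@@H](C)[C@H](O[Si](C)(C)C(C)(C)C)c2ccc(OC)c(OC)c2)C[C@H](OC)C=C[C@H]1O | intermediate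
29 | (4S,6S)-6-allyl-6-[(1S,2R)-1-[(tert-butyldimethylsilyl)oxy]-1-(3,4-dimethoxyphenyl)propan-2-yl]-4-methoxycyclohex-2-en-1-one | C=CC[C@@]1([C@@H](C)[C@H](O[Si](C)(C)C(C)(C)C)c2ccc(OC)c(OC)c2)C[C@H](OC)C=CC1=O | intermediate
30 | (4S,6S)-6-allyl-6-[(1S,2R)-1-(3,4-dimethoxyphenyl)-1-hydroxypropan-2-yl]-4-methoxycyclohex-2-en-1-one (CNP0138111.1) | C=CC[C@@]1([C@@H](C)[C@H](O)c2ccc(OC)c(OC)c2)C[C@H](OC)C=CC1=O | target

## Step count and least certain steps

Total: 16 steps. Longest linear sequence: 16 steps, from 1 to 30; 2, 10 and 15 enter along this line.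

Step 11 (key step). The most likely failure is poor discrimination between the two acetal arms, because the preference rests only on the equatorial demand of the branched C7 chain against the unbranched arm. Further risks are capture of the oxocarbenium ion by the C8 silyl ether oxygen, participation of the acetate carbonyl at C2 in place of loss of silicon, ionisation at the benzylic C8–O bond and protodesilylation of the vinylsilane by adventitious acid. The fallback fixes C6 before the ring is closed; it sets out from 9 and returns at 27. Lactone 9 is allylated once and the monoallyl lactone 11 is isolated. Ozonolysis and acetalisation as in step 5 give the mono-acetal lactone F1. A second enolate alkylation with 10, which enters anti to the C7 methyl, gives the allyl acetal lactone F2 with the C6 configuration of the target. Addition of 16 gives the lactol F3, TBSCl with imidazole gives the silyloxy ynone F4, reduction as in step 8 gives the propargylic alcohol F5 and acetylation gives the propargylic acetate F6. Semi-hydrogenation over Ni2B (from Ni(OAc)2 and NaBH4) with ethylenediamine, which leaves the terminal alkene alone, gives the (Z)-vinylsilane F7. Ring closure under the conditions of step 11, now with a single acetal arm, gives 27 directly. This line is no longer than the main route but gives up the group-selective closure, and the allyl group is present as a second π-nucleophile during the cyclisation.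

Step 5. Ozone may over-oxidise the electron-rich arene once the alkenes are consumed, and the 1,5-dialdehyde may close to a cyclic bis-acetal in place of the open one. The fallback sets out from 12 and returns at 14: dihydroxylation with OsO4 (cat.) and N-methylmorpholine N-oxide gives the tetraol F8, NaIO4 cleaves it to 13, which is then isolated and acetalised with HC(OMe)3 and CSA under strictly water-free conditions to give 14.

Step 7. The lactol may fail to open, silylation may occur at the hemiketal oxygen, imidazole may add in conjugate fashion to the ynone, or the alkynyl silicon may be lost under the basic conditions. The fallback sets out from 14 and returns at 19: the lactone is opened with MeONHMe·HCl and Me3Al to the hydroxy Weinreb amide F9, which is silylated at once with TBSCl and imidazole to the silyloxy Weinreb amide F10; addition of 16 then gives 19 without any lactol stage.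

Step 8. Face selectivity may erode if the silylalkynyl group is not clearly the smaller flank or if the C7/C8 centres oppose the catalyst, and the hindered ketone may react slowly enough for borane to attack the alkyne. The fallback sets out from 19 and returns at 20: Noyori transfer hydrogenation with RuCl[(S,S)-TsDPEN](p-cymene) in i-PrOH, in which the alkyne is recognised electronically and not by size. This fallback makes no new compound (entry F0).

Step 10. The hindered silylalkyne may stall on the poisoned catalyst or run on to the saturated silane. The fallback sets out from 21 and returns at 22: syn-hydroboration with dicyclohexylborane places boron on the silicon-bearing carbon and gives the alkenylborane F11, and protodeboronation with acetic acid, which proceeds with retention, gives 22.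

## Further compounds

F1 | step 11 | (3R,4R,5S)-3-(2,2-dimethoxyethyl)-5-(3,4-dimethoxyphenyl)-4-methyloxolan-2-one | O=C1[C@H](CC(OC)OC)[C@@H](C)[C@@H](c2ccc(OC)c(OC)c2)O1
F2 | step 11 | (3S,4R,5S)-3-allyl-3-(2,2-dimethoxyethyl)-5-(3,4-dimethoxyphenyl)-4-methyloxolan-2-one | O=C1[C@@](CC=C)(CC(OC)OC)[C@@H](C)[C@@H](c2ccc(OC)c(OC)c2)O1
F3 | step 11 | lactol from F2 and 16, 3-allyl-3-(2,2-dimethoxyethyl)-5-(3,4-dimethoxyphenyl)-4-methyl-2-[(trimethylsilyl)ethynyl]oxolan-2-ol (anomer mixture) | C=CC[C@]1(CC(OC)OC)[C@@H](C)[C@@H](c2ccc(OC)c(OC)c2)OC1(O)C#C[Si](C)(C)C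
F4 | step 11 | silyloxy ynone, 4-allyl-6-[(tert-butyldimethylsilyl)oxy]-4-(2,2-dimethoxyethyl)-6-(3,4-dimethoxyphenyl)-5-methyl-1-(trimethylsilyl)hex-1-yn-3-one | C=CC[C@](CC(OC)OC)([C@@H](C)[C@H](O[Si](C)(C)C(C)(C)C)c1ccc(OC)c(OC)c1)C(=O)C#C[Si](C)(C)C
F5 | step 11 | propargylic alcohol from F4 | C=CC[C@](CC(OC)OC)([C@@H](C)[C@H](O[Si](C)(C)C(C)(C)C)c1ccc(OC)c(OC)c1)[C@H](O)C#C[Si](C)(C)C
F6 | step 11 | propargylic acetate from F5 | C=CC[C@](CC(OC)OC)([C@@H](C)[C@H](O[Si](C)(C)C(C)(C)C)c1ccc(OC)c(OC)c1)[C@H](OC(C)=O)C#C[Si](C)(C)C
F7 | step 11 | (Z)-vinylsilane acetate with one acetal arm and the allyl group in place | C=CC[C@](CC(OC)OC)([C@@H](C)[C@H](O[Si](C)(C)C(C)(C)C)c1ccc(OC)c(OC)c1)[C@H](OC(C)=O)/C=C\[Si](C)(C)C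
F8 | step 5 | (4R,5S)-3,3-bis(2,3-dihydroxypropyl)-5-(3,4-dimethoxyphenyl)-4-methyloxolan-2-one (diastereomer mixture) | OCC(O)CC1(CC(O)CO)[C@@H](C)[C@@H](c2ccc(OC)c(OC)c2)OC1=O
F9 | step 7 | (3R,4S)-4-(3,4-dimethoxyphenyl)-2,2-bis(2,2-dimethoxyethyl)-4-hydroxy-N-methoxy-N,3-dimethylbutanamide | COC(OC)CC(CC(OC)OC)([C@@H](C)[C@H](O)c1ccc(OC)c(OC)c1)C(=O)N(C)OC
F10 | step 7 | (3R,4S)-4-[(tert-butyldimethylsilyl)oxy]-4-(3,4-dimethoxyphenyl)-2,2-bis(2,2-dimethoxyethyl)-N-methoxy-N,3-dimethylbutanamide | COC(OC)CC(CC(OC)OC)([C@@H](C)[C@H](O[Si](C)(C)C(C)(C)C)c1ccc(OC)c(OC)c1)C(=O)N(C)OC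
F0 | step 8 | none | none
F11 | step 10 | alkenylborane from 21, dicyclohexylboryl and trimethylsilyl on the same alkene carbon, boron trans to C1 | COC(OC)CC(CC(OC)OC)([C@@H](C)[C@H](O[Si](C)(C)C(C)(C)C)c1ccc(OC)c(OC)c1)[C@H](OC(C)=O)/C=C(/B(C1CCCCC1)C1CCCCC1)[Si](C)(C)C
A1 | alternative 1 | 2-allyl-4,4-dimethoxycyclohexa-2,5-dien-1-one | C=CCC1=CC(OC)(OC)C=CC1=O
A2 | alternative 1 | (E)-1,2-dimethoxy-4-(prop-1-enyl)benzene | C/C=C/c1ccc(OC)c(OC)c1
A3 | alternative 1 | 6-allyl-6-[1-(3,4-dimethoxyphenyl)-1-hydroxypropan-2-yl]-4-methoxycyclohexa-2,4-dien-1-one, configured as the target | C=CC[C@@]1([C@@H](C)[C@H](O)c2ccc(OC)c(OC)c2)C=C(OC)C=CC1=O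
A4 | alternative 2 | 2-{[(1S,2R)-1-(3,4-dimethoxyphenyl)-2-methyl-3-methylidenehex-5-en-1-yl]oxy}furan | C=CCC(=C)[C@@H](C)[C@H](Oc1ccco1)c1ccc(OC)c(OC)c1
A5 | alternative 2 | tricyclic 7-oxanorbornene ketal cycloadduct | C=CC[C@@]12C[C@H]3C=C[C@@]1(O3)O[C@H](c4ccc(OC)c(OC)c4)[C@@H]2C
A6 | alternative 3 | 3-allyl-2-methyl-3-(2-methyl-1,3-dioxolan-2-yl)hex-5-enoic acid, C7 configured as the target | C=CCC(CC=C)(C1(C)OCCO1)[C@@H](C)C(=O)O
A7 | alternative 3 | iodomethyl δ-lactone with methyl, dioxolanyl and iodomethyl equatorial | C=CC[C@]1(C2(C)OCCO2)C[C@@H](CI)OC(=O)[C@@H]1C
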